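The numbers in the tables stem from a simulated flask with constants of no real substance; scatter was added.

The constants of this flask are hidden, so you work from Wednesday's run of the same flask. There, target counts its crystals too, and target minus crystals is what stands dissolved.

- Wednesday's: substrate 0.62 M; the very flask that is asked about, followed so far
- flask: substrate 0.62 M; time 3.0 h

- Wednesday's (time / min: target / %, crystals / %): 3.00: 24.7, 6.6; 8.00: 27.7, 16.7; 15.0: 29.4, 23.1; 25.0: 29.3, 26.3; 30.0: 28.4, 27.4; 40.0: 29.1, 26.7; 50.0: 29.8, 26.4

(each reading ± 0.5 percentage points)

- what is said of target includes crystals
- crystals is a solid; its amount is given per volume of the solution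
- steps under discussion: crystals <-> target; substrate <-> target; substrate <-> isomer of the product; substrate <-> third isomer

- the target and crystals together standing at 3.0 h, as a percentage of the substrate charged
- concentration of target in solution at 3.0 h, in percent of saturation

From 25.0 min on, the crystals in Wednesday's run read about 26.7 % and the dissolved target about 2.45 % of the charge. That is 15.2 mM, our reading of the solubility.

How fast is that level reached? Take the crystal half-life, the time in which the crystals' distance from their plateau halves: between 3.00 min and 15.0 min the readings give 4.84 min. The second way follows the dissolved target's distance above its level over the same interval and gives 5.93 min. They part, and the second is the one that cheats: total target read 24.7 % at the start of the interval, less than the 29.4 % at its end, so dissolved target was still being fed as it fell.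

The gap costs little, since 3.0 h is 30.4 half-lives on the longer figure and 37.2 on the shorter. I therefore expect full saturation beside about 26.7 % of crystals. Total target looks flat from 15.0 min on, so I take its mean, 29.2 %.

The forecast gives 29.6 % and 100 %, its first figure above my mean, as it chose to “allow a small upward drift”.

The flask gives 28.3 %, a little below my mean, and 97.5 %, with 26.4 % of crystals standing.

    crystals ⇌ target, rate k1*(cs1 - [target]) while solid is left; crystals form when [target] > cs1 (solubility = 12.0 mM, k = 9.71 h⁻¹)
    substrate ⇌ target (K = 0.363, k = 19.1 h⁻¹)
    substrate ⇌ isomer of the product (K = 3.11, k = 0.226 h⁻¹)
    substrate ⇌ third isomer (K = 11.8, k = 6.30 h⁻¹)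

The neighbour flask, charged with 2.5 M of substrate and run for the same 3.0 h, takes the same count. If its crystal half-life is also 4.84 min, that is 37.2 half-lives, and the count points to a saturated solution. But the neighbour flask is not saturated: it holds 48.6 % of target, 47.6 % of the charge as crystals, so 25.0 mM stands dissolved, twice the solubility of 12 mM, beside 2.99 % of substrate and 44.6 % of third isomer.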